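**Plan**
1. Cuts: the O–CHO bond goes first. The C11=C12 bond (Wittig) then separates the C12–C16 acid arm from an 8α-silyloxydrimanal. Next, C5–C10 and C8–C9 of ring B are cut together as the retro-[4+2] of a 5α,8α-epoxydrim-6-ene. Last, C4–C5 is cut (furan alkylation), which leads to methyl geranate and 2-methylfuran.
2. Enabling feature: on ring B, H-5 and O-8 are 1,4-cis (both α), C6–C7 is a bare CH2–CH2, and C9 carries C11, which may be a carbonyl. O-8 can therefore be the ring oxygen of a furan C5=C6–C7=C8(CH3), temporarily bonded to C5 as well. C9=C10 is then an (E)-enoyl dienophile attached to the furan by the C1–C4 chain that becomes ring A.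
3. Forward: the C4–C5 bond joins the C10 and C5 building blocks, and one intramolecular furan Diels–Alder reaction closes rings A and B together. The temporary C5–O bond is cut reductively (the oxygen stays on C8), Δ5 is saturated and the auxiliary leaves. C11 serves for olefination, followed by hydrogenation, desilylation and formylation.
4. Stereochemistry: C5, C8, C9 and C10 arise in the cycloaddition (E-alkene, oxygen "inside" at both diene termini, exo tether/endo acyl, absolute sense from (S)-4-benzyloxazolidinone). H-5 is put back α by radical hydrogenation to the trans-decalin. C13 comes from (R)-4-methyloxolan-2-one.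
5. Labdane/drimane numbering is used for the cyclised compounds and, by anticipation, for the open-chain precursors.

Key step: step 4

Assumption: methyl (2E)-geranate and (4R)-4-methyloxolan-2-one are taken as catalogue chemicals of high geometric and enantiomeric purity.

Step 1
Reactants: 1 methyl (2E)-3,7-dimethylocta-2,6-dienoate (methyl geranate); 2 2-methylfuran
Product: 3 methyl (2E)-3,7-dimethyl-7-(5-methylfuran-2-yl)oct-2-enoate
Conditions: 2 (8 equiv), Ca(NTf2)2 (5 mol %), Bu4NPF6 (5 mol %), CH2Cl2, 0 °C to rt
Reagents that add atoms: none
Why: Friedel–Crafts hydroarylation: the salt pair supplies just enough acidity for Markovnikov protonation of the electron-rich C3=C4 alkene (the conjugated C9=C10 alkene is neither protonated nor nucleophilic enough to trap the cation quickly), and the tertiary C4 cation is intercepted by the large excess of the far more nucleophilic 2-methylfuran at its only free α-position, so that quaternary C4 and the C4–C5 bond are made without touching the E-enoate and without creating a stereocentre.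

Step 2
Reactants: 3 methyl (2E)-3,7-dimethyl-7-(5-methylfuran-2-yl)oct-2-enoate
Product: 4 (2E)-3,7-dimethyl-7-(5-methylfuran-2-yl)oct-2-enoic acid
Conditions: LiOH, THF/MeOH/H2O, 45 °C; cold 0.5 M HCl to pH 4
Reagents that add atoms: lithium hydroxide [Li+].[OH-]
Why: Ordinary ester saponification, in which the alkene geometry is kept and the brief, cold and weakly acidic work-up spares the dialkylfuran.

Step 3
Reactants: 4 (2E)-3,7-dimethyl-7-(5-methylfuran-2-yl)oct-2-enoic acid; 5 (4S)-4-benzyl-1,3-oxazolidin-2-one
Product: 7 (4S)-4-benzyl-3-[(2E)-3,7-dimethyl-7-(5-methylfuran-2-yl)oct-2-enoyl]-1,3-oxazolidin-2-one, via mixed pivalic anhydride 6 (not isolated)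
Conditions: PivCl, Et3N, THF, −20 °C; then LiCl, 5, −20 °C to rt
Reagents that add atoms: pivaloyl chloride CC(C)(C)C(=O)Cl (its atoms stay only in 6)
Why: N-Acylation of an oxazolidinone through the mixed pivalic anhydride with LiCl/Et3N needs neither a strong base nor an acid chloride, so that the furan survives, the enoate is not deconjugated and the auxiliary that will fix the absolute configuration is attached unchanged.

Step 4
Reactants: 7 (4S)-4-benzyl-3-[(2E)-3,7-dimethyl-7-(5-methylfuran-2-yl)oct-2-enoyl]-1,3-oxazolidin-2-one
Product: 8 (4S)-4-benzyl-3-(5α,8α-epoxydrim-6-en-11-oyl)-1,3-oxazolidin-2-one (9β-acyl, 9α-H, 10β-CH3, 8β-CH3)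
Conditions: Me2AlCl (1.6 equiv), CH2Cl2 (0.01 M), −78 to −30 °C; ice-water quench; 8 kept cold and used at once
Reagents that add atoms: none
Why: More than one equivalent of Me2AlCl turns the imide into the cationic two-point chelate [imide·AlMe2]+ with the enoyl unit locked s-cis, and the 2,5-dialkylfuran (C5=C6–C7=C8, held s-cis by its own oxygen) adds suprafacially across C9=C10 in an asynchronous [4+2] in which the electron-rich C5 leads onto the β-carbon C10 and C8 closes onto the α-carbon C9, the "ortho" pairing of a 1-oxygenated diene. The closest known reaction types are the alkylaluminium-chloride-promoted intramolecular Diels–Alder reaction of furans with a four-atom tether, which gives 1,4-epoxydecalins, and the oxazolidinone-controlled intramolecular Diels–Alder reaction of trienimides. Ring A (six-membered) closes by the C5–C10 bond through the four-carbon tether C1–C4 (1,7,9-decatriene pattern) with the tether exo, syn to the oxygen bridge, which is the low-strain way to span bridgehead C5 and C10; ring B is the six-membered ring of the cycloaddition itself, closed by both new bonds and born as a boat bridged by C5–O–C8. The C9/C10 relation (C11 cis to the C10 methyl) is copied from the E-alkene and its absolute sense comes from the benzyl group, which covers the re face of C9 so that the furan bonds to the si face; C5 and C8 follow because the exo-tether/endo-acyl transition state lets only one furan face reach that dienophile face, and the ring oxygen, being the "inside" substituent at both diene termini, ends α on C8 with the methyl β. The step needs periselectivity (both furan α-positions are blocked and β-attack would need a seven-membered ring), endo/exo and π-facial selectivity, and a favourable position of a reversible equilibrium, which the low temperature, the stronger binding of aluminium to the deconjugated product imide and the gem-dimethyl group next to the furan are expected to secure.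

Step 5
Reactants: 8 (4S)-4-benzyl-3-(5α,8α-epoxydrim-6-en-11-oyl)-1,3-oxazolidin-2-one
Product: 9 (4S)-4-benzyl-3-[8α-(triethylsilyloxy)drim-5-en-11-oyl]-1,3-oxazolidin-2-one
Conditions: Et3SiH (3 equiv), TESOTf (0.3 equiv), 2,6-di-tert-butyl-4-methylpyridine (0.1 equiv), CH2Cl2, −78 to −40 °C; Et3N quench
Reagents that add atoms: triethylsilane CC[SiH](CC)CC
Why: Proposed new method: a silylium-chain reductive SN1′ opening, in which Et3Si+ (from TESOTf) binds the bridge oxygen; C5–O ionises rather than C8–O because C5 is flanked by two quaternary carbons (relief of back strain) whereas a cation at C8 would sit next to the acyl-bearing C9; the C5–C6–C7 allyl cation has no β-hydrogen to lose and is too stabilised for methyl shifts; Et3SiH delivers hydride to its open C7 end and regenerates Et3Si+, so that the oxygen stays on C8 with its configuration and emerges already protected as the TES ether; the closest known reaction types are the Et3SiH/silyl triflate reduction of acetals and of allylic or benzylic ethers and the silyl-triflate cleavage of tert-butyl ethers.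

Step 6
Reactants: 9 (4S)-4-benzyl-3-[8α-(triethylsilyloxy)drim-5-en-11-oyl]-1,3-oxazolidin-2-one
Product: 10 (4S)-4-benzyl-3-[8α-(triethylsilyloxy)-5α-driman-11-oyl]-1,3-oxazolidin-2-one (trans-decalin)
Conditions: Mn(dpm)3 (10 mol %, dpm = dipivaloylmethanate), PhSiH3, t-BuOOH, i-PrOH, rt
Reagents that add atoms: none
Why: Metal-hydride hydrogen-atom-transfer (MHAT) hydrogenation: H· adds to the accessible C6 and the tertiary C5 radical accepts the second hydrogen on its α face because the β face is closed by the axial methyl groups on C4 and C10, which gives the thermodynamically preferred trans-decalin where surface catalysts are known to fail on 4,4-dimethyl-Δ5 olefins, while imide and silyl ether are inert.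

Step 7
Reactants: 10 (4S)-4-benzyl-3-[8α-(triethylsilyloxy)-5α-driman-11-oyl]-1,3-oxazolidin-2-one
Product: 11 8α-(triethylsilyloxy)driman-11-ol
Conditions: LiBH4, THF, 0 °C to rt
Reagents that add atoms: none
Why: Reductive cleavage of an N-acyloxazolidinone, in which the small hydride attacks the more electrophilic exocyclic (C11) carbonyl even in this crowded setting, frees the auxiliary for recovery and leaves C9 and the tertiary silyl ether untouched.

Step 8
Reactants: 11 8α-(triethylsilyloxy)driman-11-ol
Product: 12 8α-(triethylsilyloxy)driman-11-al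
Conditions: Dess–Martin periodinane, CH2Cl2, 0 °C to rt
Reagents that add atoms: none
Why: Dess–Martin oxidation is neutral and fast on hindered primary alcohols, and the formyl group on C9 is already equatorial, so that neither epimerisation nor β-elimination of the silyloxy group is expected.

Step 9
Reactants: 13 (4R)-4-methyloxolan-2-one
Product: 14 [(2R)-3-carboxy-2-methylpropyl]triphenylphosphonium bromide
Conditions: PPh3·HBr (1 equiv), neat melt, 155 °C; trituration with Et2O
Reagents that add atoms: triphenylphosphine hydrobromide Br.c1ccc(cc1)P(c1ccccc1)c1ccccc1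
Why: Phosphine opening of a protonated γ-lactone (SN2 at the O–CH2 carbon, the future C12), a known route to (3-carboxypropyl)phosphonium salts, does not touch the stereocentre, which becomes C13.

Step 10
Reactants: 12 8α-(triethylsilyloxy)driman-11-al; 14 [(2R)-3-carboxy-2-methylpropyl]triphenylphosphonium bromide
Product: 16 (11Z)-8α-(triethylsilyloxy)labd-11-en-15-oic acid (C13 spatially as in the target, 13R by the sequence rule), via carboxylate ylide 15 (not isolated)
Conditions: 14 (1.8 equiv), NaHMDS (3.6 equiv), THF, 0 °C; 12, −78 °C to rt; cold 0.5 M HCl work-up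
Reagents that add atoms: sodium bis(trimethylsilyl)amide C[Si](C)(C)[N-][Si](C)(C)C.[Na+] (sodium stays only in 15)
Why: Wittig olefination with a non-stabilised carboxylate-bearing ylide (the type used for prostanoid side chains) joins C11 to C12; addition to the aldehyde at low temperature should outrun enolisation, the equatorial C8–O bond lies nearly orthogonal to the π system of a C9 enolate so that β-elimination is disfavoured, and the alkene geometry (Z expected) is of no consequence.

Step 11
Reactants: 16 (11Z)-8α-(triethylsilyloxy)labd-11-en-15-oic acid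
Product: 17 (13S)-8α-(triethylsilyloxy)labdan-15-oic acid
Conditions: H2 (1 atm), Pt/C, EtOAc, rt
Reagents that add atoms: none
Why: Heterogeneous hydrogenation of the disubstituted alkene over platinum, which migrates double bonds far less than palladium, so that the allylic stereocentre C13 is kept and the former activating carbon C11 ends as the CH2 group of the target.

Step 12
Reactants: 17 (13S)-8α-(triethylsilyloxy)labdan-15-oic acid
Product: 18 (13S)-8α-hydroxylabdan-15-oic acid (labdanolic acid)
Conditions: HF·pyridine, THF, 0 °C to rt
Reagents that add atoms: none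
Why: Fluoride-driven cleavage of the Si–O bond under buffered conditions that do not ionise the tertiary C8–O bond, so that C8 is unchanged.

Step 13
Reactants: 18 (13S)-8α-hydroxylabdan-15-oic acid
Product: 19 (13S)-8α-formyloxylabdan-15-oic acid (target)
Conditions: acetic formic anhydride, pyridine, DMAP (cat.), CH2Cl2, −20 °C to rt; aqueous work-up
Reagents that add atoms: acetic formic anhydride CC(=O)OC=O
Why: O-Formylation with the mixed anhydride, whose formyl carbonyl is by far the more electrophilic and small enough for the hindered equatorial tertiary alcohol; acyl transfer takes place at oxygen, so C8 keeps its configuration, and the carboxylic acid is recovered free after the aqueous work-up.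

**Compound list**
1 | methyl (2E)-3,7-dimethylocta-2,6-dienoate | COC(=O)/C=C(\C)CCC=C(C)C | starting material
2 | 2-methylfuran | Cc1ccco1 | starting material
3 | methyl (2E)-3,7-dimethyl-7-(5-methylfuran-2-yl)oct-2-enoate | COC(=O)/C=C(\C)CCCC(C)(C)c1ccc(C)o1 | intermediate
4 | (2E)-3,7-dimethyl-7-(5-methylfuran-2-yl)oct-2-enoic acid | OC(=O)/C=C(\C)CCCC(C)(C)c1ccc(C)o1 | intermediate
5 | (4S)-4-benzyl-1,3-oxazolidin-2-one | O=C1N[C@@H](Cc2ccccc2)CO1 | starting material
6 | mixed anhydride of 4 and pivalic acid | CC(C)(C)C(=O)OC(=O)/C=C(\C)CCCC(C)(C)c1ccc(C)o1 | intermediate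
7 | (4S)-4-benzyl-3-[(2E)-3,7-dimethyl-7-(5-methylfuran-2-yl)oct-2-enoyl]-1,3-oxazolidin-2-one | O=C1OC[C@H](Cc2ccccc2)N1C(=O)/C=C(\C)CCCC(C)(C)c3ccc(C)o3 | intermediate
8 | (4S)-4-benzyl-3-(5α,8α-epoxydrim-6-en-11-oyl)-1,3-oxazolidin-2-one | O=C1OC[C@H](Cc2ccccc2)N1C(=O)[C@@H]3[C@@]4(C)CCCC(C)(C)[C@]45C=C[C@@]3(C)O5 | intermediate
9 | (4S)-4-benzyl-3-[8α-(triethylsilyloxy)drim-5-en-11-oyl]-1,3-oxazolidin-2-one | O=C1OC[C@H](Cc2ccccc2)N1C(=O)[C@@H]3[C@@]4(C)CCCC(C)(C)C4=CC[C@@]3(C)O[Si](CC)(CC)CC | intermediate
10 | (4S)-4-benzyl-3-[8α-(triethylsilyloxy)-5α-driman-11-oyl]-1,3-oxazolidin-2-one | O=C1OC[C@H](Cc2ccccc2)N1C(=O)[C@@H]3[C@@]4(C)CCCC(C)(C)[C@@H]4CC[C@@]3(C)O[Si](CC)(CC)CC | intermediate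
11 | 8α-(triethylsilyloxy)driman-11-ol | OC[C@@H]1[C@@]2(C)CCCC(C)(C)[C@@H]2CC[C@@]1(C)O[Si](CC)(CC)CC | intermediate
12 | 8α-(triethylsilyloxy)driman-11-al | O=C[C@@H]1[C@@]2(C)CCCC(C)(C)[C@@H]2CC[C@@]1(C)O[Si](CC)(CC)CC | intermediate
13 | (4R)-4-methyloxolan-2-one | C[C@H]1COC(=O)C1 | starting material
14 | [(2R)-3-carboxy-2-methylpropyl]triphenylphosphonium bromide | C[C@@H](C[P+](c1ccccc1)(c1ccccc1)c1ccccc1)CC(=O)O.[Br-] | intermediate
15 | sodium (3R)-3-methyl-4-(triphenyl-λ5-phosphanylidene)butanoate | C[C@@H](C=P(c1ccccc1)(c1ccccc1)c1ccccc1)CC(=O)[O-].[Na+] | intermediate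
16 | (11Z)-8α-(triethylsilyloxy)labd-11-en-15-oic acid | C[C@@H](/C=C\[C@@H]1[C@@]2(C)CCCC(C)(C)[C@@H]2CC[C@@]1(C)O[Si](CC)(CC)CC)CC(=O)O | intermediate
17 | (13S)-8α-(triethylsilyloxy)labdan-15-oic acid | C[C@@H](CC[C@@H]1[C@@]2(C)CCCC(C)(C)[C@@H]2CC[C@@]1(C)O[Si](CC)(CC)CC)CC(=O)O | intermediate
18 | (13S)-8α-hydroxylabdan-15-oic acid | C[C@@H](CC[C@@H]1[C@@]2(C)CCCC(C)(C)[C@@H]2CC[C@@]1(C)O)CC(=O)O | intermediate
19 | (13S)-8α-formyloxylabdan-15-oic acid | C[C@@H](CC[C@@H]1[C@@]2(C)CCCC(C)(C)[C@@H]2CC[C@@]1(C)OC=O)CC(=O)O | target

Total step count: 13. Longest linear sequence: 12 (steps 1–8 and 10–13).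

**Steps most likely to fail**

Step 5. Three things may go wrong. Ionisation may take place on the C8 side, followed by proton loss. The Lewis acid may induce cycloreversion before hydride transfer. Silylation of the crowded bridge oxygen may be too slow.
- The fallback uses known reaction types, sets out from 8 and returns at 10.
- The alkene of 8 is hydrogenated at once (H2, Pd/C, EtOAc), which rules out cycloreversion and gives the saturated 5α,8α-epoxy imide F1.
- Ionic hydrogenation (Et3SiH, BF3·OEt2, CH2Cl2, low temperature) then cleaves the more strained C5–O bond. It delivers hydride to the open α face of the C5 cation, while the neighbouring acyl group keeps the C8–O bond from ionising. This gives the 8α-hydroxy trans-decalin imide F2.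
- Silylation (TESOTf, 2,6-lutidine) leads to 10.

Step 4. The cycloaddition may be slow at the fully substituted termini C5 and C10. The equilibrium may lie on the side of the open furan. Cycloreversion may occur during work-up. Facial selectivity may erode if the reaction has to be warmed into the reversible regime.
- The fallback sets out from 4 and returns at 11. It replaces the bulky chelated imide by a small, one-point-activated ester, and the auxiliary by a catalyst.
- Acid 4 is esterified (CF3CH2OH, EDC·HCl, DMAP) to the trifluoroethyl enoate F3.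
- A chiral cationic oxazaborolidine (B-o-tolyl, from α,α-diphenylprolinol, activated by Tf2NH) is used in the antipode that leaves the si face of C9 open. This catalyst class is known to add furan to trifluoroethyl acrylate and to cyclise trienes. At −78 °C it gives the 5α,8α-epoxydrim-6-enoate F4.
- The operations of steps 5 and 6 convert F4 into the Δ5 silyl ether ester F5 and then the trans-decalin ester F6.
- LiAlH4 reduces F6 to 11.

Step 1. Acid-induced oligomerisation of 2-methylfuran may outrun alkene protonation. The tertiary cation may cyclise onto the enoate. The enoate geometry may drift.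
- The fallback sets out from 1 and returns at 3. The cation precursor is made first and ionised without any Brønsted acid.
- Dry HCl (CH2Cl2, 0 °C) adds selectively to the electron-rich alkene of 1 and gives the tertiary chloride F7.
- F7 alkylates 2 (excess) under SnCl4 (substoichiometric) with 2,6-di-tert-butylpyridine in CH2Cl2 at −78 to −20 °C. This is the Lewis-acid tert-alkylation of a π-nucleophile, and it gives 3.

**Further compounds**
F1 | step 5 | (4S)-4-benzyl-3-(5α,8α-epoxydriman-11-oyl)-1,3-oxazolidin-2-one | O=C1OC[C@H](Cc2ccccc2)N1C(=O)[C@@H]3[C@@]4(C)CCCC(C)(C)[C@]45CC[C@@]3(C)O5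
F2 | step 5 | (4S)-4-benzyl-3-(8α-hydroxy-5α-driman-11-oyl)-1,3-oxazolidin-2-one | O=C1OC[C@H](Cc2ccccc2)N1C(=O)[C@@H]3[C@@]4(C)CCCC(C)(C)[C@@H]4CC[C@@]3(C)O
F3 | step 4 | 2,2,2-trifluoroethyl (2E)-3,7-dimethyl-7-(5-methylfuran-2-yl)oct-2-enoate | FC(F)(F)COC(=O)/C=C(\C)CCCC(C)(C)c1ccc(C)o1
F4 | step 4 | 2,2,2-trifluoroethyl 5α,8α-epoxydrim-6-en-11-oate | FC(F)(F)COC(=O)[C@@H]1[C@@]2(C)CCCC(C)(C)[C@]23C=C[C@@]1(C)O3
F5 | step 4 | 2,2,2-trifluoroethyl 8α-(triethylsilyloxy)drim-5-en-11-oate | FC(F)(F)COC(=O)[C@@H]1[C@@]2(C)CCCC(C)(C)C2=CC[C@@]1(C)O[Si](CC)(CC)CC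
F6 | step 4 | 2,2,2-trifluoroethyl 8α-(triethylsilyloxy)-5α-driman-11-oate | FC(F)(F)COC(=O)[C@@H]1[C@@]2(C)CCCC(C)(C)[C@@H]2CC[C@@]1(C)O[Si](CC)(CC)CC
F7 | step 1 | methyl (2E)-7-chloro-3,7-dimethyloct-2-enoate | COC(=O)/C=C(\C)CCCC(C)(C)Cl
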